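**Plan**
1. Retrosynthesis: the eight benzyl ethers come off first, then the upper interflavan bond C4(top unit)–C8(middle unit), then the lower one C4(middle unit)–C8(lower unit), which leads back to (−)-epiafzelechin. In the top 7,4'-dihydroxyflavan unit, ring C is cut at O1–C2 and at C3–C4.
2. Feature used: in the top unit O1 and C4 sit on the neighbouring carbons C8a and C4a of ring A (a salicylaldehyde pattern), C2 carries ring B, and C3 is the only CH2 of ring C. Ring C therefore maps onto a phenol oxygen, a formyl carbon and the β- and α-carbons of a cinnamaldehyde.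
3. Forward, top unit: an amine-catalysed domino oxa-Michael/aldol condensation forms O1–C2 and then closes ring C through the C3–C4 bond. The formyl group on C3 that makes this possible is removed by decarbonylation, and Markovnikov hydration turns C4 into an electrophile.
4. Forward, lower units: benzylated epiafzelechin is oxidized at C4 and coupled with itself (4β→8). The top-unit cation is then attached to C8 of the upper unit of this dimer, and hydrogenolysis finishes the synthesis.
5. Stereochemistry: C2 of the top unit comes from the prolinol catalyst in the domino step. C4 of the top unit (2,4-trans) and C4 of the middle unit (3,4-trans) come from attack of the arene on the flavan-4-yl cations anti to the 2-aryl and the 3-hydroxyl group. All other centres come from (−)-epiafzelechin.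

Key step: step 2

Remark: (−)-epiafzelechin (2R,3R) is taken as a catalogue compound, and the (S)-configured prolinol ether is assumed to shield the Re face of the iminium β-carbon as in its other β-additions (if the sense were opposite, its enantiomer would be used).

**Route**

Step 1
Reactants: 1 4-(benzyloxy)benzaldehyde
Product: 2 (E)-3-[4-(benzyloxy)phenyl]prop-2-enal
Conditions: Ph3P=CHCHO (1.1 equiv), toluene, 80 °C
Reagents that add atoms: (triphenylphosphoranylidene)acetaldehyde O=CC=P(c1ccccc1)(c1ccccc1)c1ccccc1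
Why: Wittig olefination with the stabilized formylmethylene ylide should give the (E)-enal through the thermodynamically favoured anti oxaphosphetane, and no stereocenter is formed.

Step 2
Reactants: 2 (E)-3-[4-(benzyloxy)phenyl]prop-2-enal, 3 4-(benzyloxy)-2-hydroxybenzaldehyde
Product: 6 (R)-7-(benzyloxy)-2-[4-(benzyloxy)phenyl]-2H-chromene-3-carbaldehyde, via oxa-Michael enamine 4 (not isolated), via aldol enamine 5 (not isolated)
Conditions: (S)-2-[diphenyl(trimethylsilyloxy)methyl]pyrrolidine (20 mol%), 2-nitrobenzoic acid (20 mol%), toluene, 4 Å MS, 0 °C to rt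
Reagents that add atoms: none
Why: The secondary amine condenses with enal 2 to an (E)-iminium ion, the phenolic oxygen of 3 adds to its β-carbon (future C2) to give enamine 4, the enamine carbon (future C3) attacks the neighbouring formyl carbon (future C4) in an intramolecular aldol addition to 5, and loss of water and of the catalyst gives the conjugated enal 6. The closest known reaction type is the diarylprolinol-silyl-ether-catalysed domino oxa-Michael/aldol condensation of salicylaldehydes with cinnamaldehydes to 2-aryl-2H-chromene-3-carbaldehydes. Ring C is closed by the C3–C4 bond in a 6-(enolexo)-exo-trig aldol closure, which is possible only because O1 and C4 sit on the adjacent carbons C8a and C4a of ring A. The only stereocenter that survives, C2, is set by the catalyst: its diphenyl(silyloxy)methyl group shields the Re face of the β-carbon of the iminium ion, so oxygen should add to the Si face and give the (R)-chromene, which has the spatial arrangement of the (2S)-flavan of the target, while the carbinol centre at C4 of 5 is erased by dehydration. The step needs chemoselectivity (productive iminium formation at the enal, not at the aryl aldehyde) and suppression of the reversible, unselective oxa-Michael background; the fast, irreversible aldol dehydration that follows the C–O bond formation and the acid co-catalyst should secure both.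

Step 3
Reactants: 6 (R)-7-(benzyloxy)-2-[4-(benzyloxy)phenyl]-2H-chromene-3-carbaldehyde
Product: 7 (S)-7-(benzyloxy)-2-[4-(benzyloxy)phenyl]-2H-chromene
Conditions: RhCl(PPh3)3 (1.1 equiv), toluene, 90 °C, argon, exclusion of light
Reagents that add atoms: none
Why: Tsuji–Wilkinson decarbonylation (oxidative addition of the formyl C–H bond to monovalent rhodium, CO de-insertion, C–H reductive elimination) should replace the helper formyl group on C3 by hydrogen without touching C2, whose descriptor changes from R to S only because C3 loses CIP priority.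

Step 4
Reactants: 7 (S)-7-(benzyloxy)-2-[4-(benzyloxy)phenyl]-2H-chromene
Product: 9 (2S)-7-(benzyloxy)-2-[4-(benzyloxy)phenyl]chroman-4-ol as a mixture of C4 epimers, via silyl peroxide 8 (not isolated)
Conditions: Co(acac)2 (10 mol%), PhSiH3, O2 (1 atm), THF, rt; then PPh3; aqueous work-up
Reagents that add atoms: dioxygen O=O
Why: Mukaiyama hydration: hydrogen-atom transfer from a cobalt hydride to C3 gives the benzylic C4 radical, which is trapped by O2, so that the hydroxyl group should end up at C4 (Markovnikov) as a mixture of epimers, which does not matter because C4 is ionized in step 8.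

Step 5
Reactants: 10 (−)-epiafzelechin
Product: 11 (2R,3R)-5,7-bis(benzyloxy)-2-[4-(benzyloxy)phenyl]chroman-3-ol
Conditions: BnBr (3.3 equiv), K2CO3, DMF, 0 °C to rt
Reagents that add atoms: benzyl bromide BrCc1ccccc1
Why: Williamson ether synthesis on the three phenols, which are far more acidic than the secondary 3-hydroxyl group, with a mild base that should leave C2 and C3 untouched; no new stereocenter.

Step 6
Reactants: 11 (2R,3R)-5,7-bis(benzyloxy)-2-[4-(benzyloxy)phenyl]chroman-3-ol
Product: 12 4β-(2-ethoxyethoxy) ether of 11 (2,3-cis-3,4-trans)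
Conditions: DDQ (2 equiv), 2-ethoxyethanol (5 equiv), CH2Cl2, rt
Reagents that add atoms: 2-ethoxyethanol CCOCCO
Why: Benzylic oxidation by hydride abstraction with DDQ at C4, whose cation is stabilized by the 5,7-dioxygenated ring A, and capture by the alcohol on the β face, anti to the 3-hydroxyl group, should give the 3,4-trans ether, a centre that is ionized again in step 7.

Step 7
Reactants: 12 4β-(2-ethoxyethoxy) ether of 11, 11 (2R,3R)-5,7-bis(benzyloxy)-2-[4-(benzyloxy)phenyl]chroman-3-ol (3 equiv)
Product: 13 5,7,4'-tri-O-benzylepiafzelechin-(4β→8)-5,7,4'-tri-O-benzylepiafzelechin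
Conditions: TMSOTf (0.1 equiv), CH2Cl2, −78 °C; Et3N quench
Reagents that add atoms: none
Why: Lewis-acid-promoted Friedel–Crafts-type flavan coupling: TMSOTf ionizes the C4 ether, and C8 of a second molecule of 11, the most nucleophilic ring-A position, should attack the cation anti to the 3-hydroxyl group, which sets C4 of the future middle unit as 4β (3,4-trans), while the excess of 11 holds back higher oligomers.

Step 8
Reactants: 9 (2S)-7-(benzyloxy)-2-[4-(benzyloxy)phenyl]chroman-4-ol, 13 5,7,4'-tri-O-benzylepiafzelechin-(4β→8)-5,7,4'-tri-O-benzylepiafzelechin (1.5 equiv)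
Product: 14 (2S)-7,4'-bis(benzyloxy)flavan-(4β→8)-5,7,4'-tri-O-benzylepiafzelechin-(4β→8)-5,7,4'-tri-O-benzylepiafzelechin
Conditions: TMSOTf (0.2 equiv), CH2Cl2, 4 Å MS, −78 to −40 °C; Et3N quench
Reagents that add atoms: none
Why: The same Friedel–Crafts-type coupling: ionization of the benzylic alcohol gives the flavan-4-yl cation stabilized by O1 and the para 7-benzyloxy group, and the only free C8 of 13 (upper unit) should attack it pseudo-axially on the face anti to the equatorial 2-aryl group, which sets C4 of the top unit as R (2,4-trans).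

Step 9
Reactants: 14 (2S)-7,4'-bis(benzyloxy)flavan-(4β→8)-5,7,4'-tri-O-benzylepiafzelechin-(4β→8)-5,7,4'-tri-O-benzylepiafzelechin
Product: 15 (2S)-7,4'-dihydroxyflavan-(4β→8)-epiafzelechin-(4β→8)-epiafzelechin (CNP0257624.1)
Conditions: H2 (1 atm), Pd(OH)2/C, THF/MeOH/H2O, rt
Reagents that add atoms: none
Why: Hydrogenolysis of the eight benzyl ethers over Pd(OH)2/C under neutral conditions should free all phenols and leave the doubly benzylic interflavan C–C bonds, the ring-C ether bonds and all seven stereocenters untouched.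

**Compound list**
1 | 4-(benzyloxy)benzaldehyde | O=Cc1ccc(OCc2ccccc2)cc1 | starting material
2 | (E)-3-[4-(benzyloxy)phenyl]prop-2-enal | O=C/C=C/c1ccc(OCc2ccccc2)cc1 | intermediate
3 | 4-(benzyloxy)-2-hydroxybenzaldehyde | O=Cc1ccc(OCc2ccccc2)cc1O | starting material
4 | oxa-Michael enamine: (E)-enamine of the (S)-prolinol silyl ether catalyst with (3S)-3-[5-(benzyloxy)-2-formylphenoxy]-3-[4-(benzyloxy)phenyl]propanal | O=Cc1ccc(OCc2ccccc2)cc1O[C@@H](/C=C/N1CCC[C@H]1C(O[Si](C)(C)C)(c1ccccc1)c1ccccc1)c1ccc(OCc2ccccc2)cc1 | intermediate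
5 | aldol enamine: (2R)-7-(benzyloxy)-2-[4-(benzyloxy)phenyl]-3-(aminomethylidene)chroman-4-ol whose amino group is the pyrrolidine nitrogen of the catalyst (C4 epimers) | OC1C(=CN2CCC[C@H]2C(O[Si](C)(C)C)(c2ccccc2)c2ccccc2)[C@@H](c2ccc(OCc3ccccc3)cc2)Oc2cc(OCc3ccccc3)ccc12 | intermediate
6 | (R)-7-(benzyloxy)-2-[4-(benzyloxy)phenyl]-2H-chromene-3-carbaldehyde | O=CC1=Cc2ccc(OCc3ccccc3)cc2O[C@@H]1c1ccc(OCc2ccccc2)cc1 | intermediate
7 | (S)-7-(benzyloxy)-2-[4-(benzyloxy)phenyl]-2H-chromene | C1=Cc2ccc(OCc3ccccc3)cc2O[C@@H]1c1ccc(OCc2ccccc2)cc1 | intermediate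
8 | silyl peroxide: (2S)-7-(benzyloxy)-2-[4-(benzyloxy)phenyl]-4-[(phenylsilyl)peroxy]chromane (C4 epimers) | c1ccc(cc1)[SiH2]OOC1C[C@@H](c2ccc(OCc3ccccc3)cc2)Oc2cc(OCc3ccccc3)ccc12 | intermediate
9 | (2S)-7-(benzyloxy)-2-[4-(benzyloxy)phenyl]chroman-4-ol (C4 epimers) | OC1C[C@@H](c2ccc(OCc3ccccc3)cc2)Oc2cc(OCc3ccccc3)ccc12 | intermediate
10 | (−)-epiafzelechin, (2R,3R)-2-(4-hydroxyphenyl)chromane-3,5,7-triol | Oc1cc(O)c2c(c1)O[C@H](c1ccc(O)cc1)[C@H](O)C2 | starting material
11 | (2R,3R)-5,7-bis(benzyloxy)-2-[4-(benzyloxy)phenyl]chroman-3-ol (5,7,4'-tri-O-benzylepiafzelechin) | c1ccc(COc2cc(OCc3ccccc3)c3c(c2)O[C@H](c2ccc(OCc4ccccc4)cc2)[C@H](O)C3)cc1 | intermediate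
12 | 4β-(2-ethoxyethoxy)-5,7,4'-tri-O-benzylepiafzelechin (2,3-cis-3,4-trans) | c1ccc(COc2cc(OCc3ccccc3)c3c(c2)O[C@H](c2ccc(OCc4ccccc4)cc2)[C@H](O)[C@H]3OCCOCC)cc1 | intermediate
13 | 5,7,4'-tri-O-benzylepiafzelechin-(4β→8)-5,7,4'-tri-O-benzylepiafzelechin (both 3-OH free) | c1ccc(COc2cc(OCc3ccccc3)c3c(c2)O[C@H](c2ccc(OCc4ccccc4)cc2)[C@H](O)[C@H]3c2c(OCc3ccccc3)cc(OCc3ccccc3)c3c2O[C@H](c2ccc(OCc4ccccc4)cc2)[C@H](O)C3)cc1 | intermediate
14 | (2S)-7,4'-bis(benzyloxy)flavan-(4β→8)-5,7,4'-tri-O-benzylepiafzelechin-(4β→8)-5,7,4'-tri-O-benzylepiafzelechin (top unit 2S,4R, 2,4-trans) | c5ccccc5COc1ccc([C@@H]2C[C@@H](c3c(OCc5ccccc5)cc(OCc5ccccc5)c4c3O[C@H](c3ccc(OCc5ccccc5)cc3)[C@H](O)[C@H]4c3c(OCc5ccccc5)cc(OCc5ccccc5)c4c3O[C@H](c3ccc(OCc5ccccc5)cc3)[C@H](O)C4)c3ccc(OCc5ccccc5)cc3O2)cc1 | intermediate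
15 | (2S)-7,4'-dihydroxyflavan-(4β→8)-epiafzelechin-(4β→8)-epiafzelechin, CNP0257624.1 (top unit 2S,4R; middle and lower units 2R,3R; both interflavan bonds β) | Oc1ccc([C@@H]2C[C@@H](c3c(O)cc(O)c4c3O[C@H](c3ccc(O)cc3)[C@H](O)[C@H]4c3c(O)cc(O)c4c3O[C@H](c3ccc(O)cc3)[C@H](O)C4)c3ccc(O)cc3O2)cc1 | target

**Count**
Total steps: 9. Longest linear sequence: 6 steps (steps 1, 2, 3, 4, 8, 9).

**Steps most likely to fail**

Step 8. What may go wrong: attack of the cation at the C6 positions of 13 instead of C8, partial formation of the 2,4-cis epimer, self-condensation of 9, and acid-induced fission of the interflavan bond already present. Fallback (sets out from 12, uses 9 and 11, comes back at 14): the order of the two interflavan couplings is reversed with orthogonal activation of C4. Compound 12 with thiophenol and BF3·OEt2 gives 4β-(phenylthio)-5,7,4'-tri-O-benzylepiafzelechin F8. F8 in excess, whose thioether is inert to the hard Lewis acid and which offers the nucleophilic sites of a single flavan unit, is coupled with 9 (BF3·OEt2, CH2Cl2, −78 °C) to the top–middle dimer (2S)-7,4'-bis(benzyloxy)flavan-(4β→8)-4β-(phenylthio)-5,7,4'-tri-O-benzylepiafzelechin F9. The thioether of F9 is then activated with the thiophilic salt AgBF4 in the presence of excess 11, which forms the lower 4β→8 bond and gives 14.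

Step 3. What may go wrong: loss of configurational purity at C2 on heating, through reversible electrocyclic opening of the 2H-chromene or through rhodium-hydride migration of the double bond into the achiral 4H-chromene, and sluggish CO extrusion from the α-substituted enal. Fallback (sets out from 6, comes back at 14): the ring is saturated before the formyl group is removed. Copper-hydride conjugate reduction of 6 ([(Ph3P)CuH]6 catalytic, PhMe2SiH, then buffered hydrolysis of the silyl enol ether) gives (2S)-7-(benzyloxy)-2-[4-(benzyloxy)phenyl]chromane-3-carbaldehyde F5, in which neither racemization pathway exists. Decarbonylation with RhCl(PPh3)3 gives (2S)-7-(benzyloxy)-2-[4-(benzyloxy)phenyl]chromane F6. DDQ with 2-ethoxyethanol oxidizes the ring-A-activated C4 to (2S)-7-(benzyloxy)-2-[4-(benzyloxy)phenyl]-4-(2-ethoxyethoxy)chromane F7, which takes the place of 9 in step 8 (TMSOTf, 13) and gives 14.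

Step 2. What may go wrong: slow oxa-Michael addition to the electron-rich iminium ion and erosion of the enantiomeric purity through the reversible, uncatalysed addition. Fallback (sets out from 2 and 3, comes back at 7): C2 is set by a metal-catalysed allylic substitution and the same C3–C4 bond is closed as a double bond by metathesis. Wittig methylenation of 3 (Ph3PCH3Br, KOtBu, THF) gives 5-(benzyloxy)-2-ethenylphenol F1. Luche reduction of 2 (NaBH4, CeCl3, MeOH) gives (E)-3-[4-(benzyloxy)phenyl]prop-2-en-1-ol F2, which is converted into its methyl carbonate F3 (ClCO2Me, pyridine). Asymmetric allylic etherification of F1 with F3 ([Ir(cod)Cl]2, chiral phosphoramidite, base) should give the branched ether (S)-4-(benzyloxy)-2-({1-[4-(benzyloxy)phenyl]prop-2-en-1-yl}oxy)-1-ethenylbenzene F4. Ring-closing metathesis with the second-generation Grubbs catalyst then gives 7, so that steps 2 and 3 are not needed.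

**Further compounds**
F1 | step 2 | 5-(benzyloxy)-2-ethenylphenol | C=Cc1ccc(OCc2ccccc2)cc1O
F2 | step 2 | (E)-3-[4-(benzyloxy)phenyl]prop-2-en-1-ol | OC/C=C/c1ccc(OCc2ccccc2)cc1
F3 | step 2 | (E)-3-[4-(benzyloxy)phenyl]prop-2-en-1-yl methyl carbonate | COC(=O)OC/C=C/c1ccc(OCc2ccccc2)cc1
F4 | step 2 | (S)-4-(benzyloxy)-2-({1-[4-(benzyloxy)phenyl]prop-2-en-1-yl}oxy)-1-ethenylbenzene | C=Cc1ccc(OCc2ccccc2)cc1O[C@@H](C=C)c1ccc(OCc2ccccc2)cc1
F5 | step 3 | (2S)-7-(benzyloxy)-2-[4-(benzyloxy)phenyl]chromane-3-carbaldehyde (C3 epimers) | O=CC1Cc2ccc(OCc3ccccc3)cc2O[C@@H]1c1ccc(OCc2ccccc2)cc1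
F6 | step 3 | (2S)-7-(benzyloxy)-2-[4-(benzyloxy)phenyl]chromane | C1Cc2ccc(OCc3ccccc3)cc2O[C@@H]1c1ccc(OCc2ccccc2)cc1
F7 | step 3 | (2S)-7-(benzyloxy)-2-[4-(benzyloxy)phenyl]-4-(2-ethoxyethoxy)chromane (C4 epimers) | CCOCCOC1C[C@@H](c2ccc(OCc3ccccc3)cc2)Oc2cc(OCc3ccccc3)ccc12
F8 | step 8 | 4β-(phenylthio)-5,7,4'-tri-O-benzylepiafzelechin | c1ccc(COc2cc(OCc3ccccc3)c3c(c2)O[C@H](c2ccc(OCc4ccccc4)cc2)[C@H](O)[C@H]3Sc2ccccc2)cc1
F9 | step 8 | (2S)-7,4'-bis(benzyloxy)flavan-(4β→8)-4β-(phenylthio)-5,7,4'-tri-O-benzylepiafzelechin | c5ccccc5COc1ccc([C@@H]2C[C@@H](c3c(OCc5ccccc5)cc(OCc5ccccc5)c4c3O[C@H](c3ccc(OCc5ccccc5)cc3)[C@H](O)[C@H]4Sc3ccccc3)c3ccc(OCc5ccccc5)cc3O2)cc1
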